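**Retrosynthetic overview**

1. The target, siphonaxanthin 19-dodecanoate, is cut at C11=C12: a Wittig reaction joins a C25 polyenyl ylide (ε end) to a C15 lactol (β end). The lactol ring holds C19 and C11 cis on C9=C10 and releases only the C19 hydroxyl for the laurate; C8 is carried as a carbinol and oxidised last.
2. The C25 unit comes from an ε-C15 phosphonium salt and commercial C10 trienedial (C11'=C12'). The C15 lactol comes from (4R,6R)-actinol via enol triflate, allyl group, aldehyde and a Nozaki–Hiyama–Kishi coupling with 4-bromofuran-2(5H)-one.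
3. Enabling feature: the ε-ring C1'–C6' with C7' is two head-to-tail C5 units. C1'(CH3)2–C2'–C3' is the β-carbon, α-carbon and carbonyl carbon of 3-methylbut-2-enal (a 1,3-dielectrophile). C4'–C5'(CH3)–C6'(–C7') is C4, C3 and C2 of a 3-methylbut-2-enoate (a 1,3-dinucleophile as its C4 phosphorane). One [3+3] phosphorane annulation therefore makes C6'–C1' and C4'–C3' and delivers the whole C10 end group as a cyclohexa-1,3-diene ester.
4. That diene carries both ε-ring stereocentres in latent form. Catalyst-controlled epoxidation of C3'=C4' sets C3'–O. A retentive palladium amination at C4', followed by allylic diazene retro-ene loss of N2, relays it across the ring to C6'–H and places the double bond at C4'=C5'.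
5. Rings: the ε-ring is formed in step 2 and is the only carbocycle built. The β-ring is taken intact from actinol. The temporary butenolide/lactol ring comes from the bromofuranone and is opened in step 19.

Key step: step 2

Remark: positions are given in carotenoid numbering; the four intermediates between the chromium-mediated coupling and the final oxidation are carried as C8 epimers (the lactol also as anomers) and their SMILES leave that centre open because it becomes the ketone; the two commercial C5 esters are E/Z mixtures and are drawn E.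

**Route**

Step 1
Reactants: 1 ethyl (E)-4-bromo-3-methylbut-2-enoate; 2 triphenylphosphine
Product: 3 [(E)-3-(ethoxycarbonyl)-2-methylprop-2-en-1-yl]triphenylphosphonium bromide
Conditions: toluene, 23 °C
Reagents that add atoms: none
Why: SN2 quaternisation of the primary allylic bromide by the phosphine (Wittig salt formation); no stereocentre is involved.

Step 2
Reactants: 3 [(E)-3-(ethoxycarbonyl)-2-methylprop-2-en-1-yl]triphenylphosphonium bromide; 4 3-methylbut-2-enal
Product: 7 ethyl 2,6,6-trimethylcyclohexa-1,3-diene-1-carboxylate (ethyl safranate), via allylidene phosphorane 5 (not isolated), via Michael adduct ylide 6 (not isolated)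
Conditions: NaH, THF, 0 °C; then 4, 0 → 65 °C
Reagents that add atoms: none
Why: The ambident phosphorane 5 adds through its γ-carbon (C6', α to the ester) to the β-carbon of the enal (C1', a vinylogous Michael addition that creates the quaternary centre), proton transfer gives ylide 6, and intramolecular Wittig olefination of C4' onto the aldehyde carbon C3' closes the six-membered ring (6-exo attack of the ylide carbon on C=O, then loss of Ph3PO). The closest known reaction type is the [3+3] annulation of enals with ester-substituted allylidene phosphoranes, the established entry to safranic esters. Should 5 attack the aldehyde first, the (Z)-trienoate so formed closes the same C1'–C6' bond by thermal disrotatory 6π electrocyclisation and isomerises to the same conjugated diene, so both courses converge on 7. No stereocentre is formed, and this is intended: the step leaves C3'=C4' and C5'=C6' as the latent C3' and C6' stereocentres. The selectivity needed is regiochemical (C6' to C1' and C4' to C3', not the reverse), and it is secured by the ester, which makes C6' the soft vinylogous donor and leaves the ylide carbon C4' as the only centre able to olefinate.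

Step 3
Reactants: 7 ethyl 2,6,6-trimethylcyclohexa-1,3-diene-1-carboxylate
Product: 8 ethyl (1S,6R)-2,4,4-trimethyl-7-oxabicyclo[4.1.0]hept-2-ene-3-carboxylate (the C3',C4' epoxide)
Conditions: (S,S)-(salen)MnCl [chloro (S,S)-N,N'-bis(3,5-di-tert-butylsalicylidene)cyclohexane-1,2-diamine manganese, trivalent manganese] (5 mol %), 4-phenylpyridine N-oxide, aq NaOCl (pH 11.3), CH2Cl2, 0 °C
Reagents that add atoms: sodium hypochlorite, [Na+].[O-]Cl
Why: Jacobsen–Katsuki epoxidation attacks only the cis-disubstituted, electron-richer C3'=C4' bond (the ester-bearing tetrasubstituted C5'=C6' bond is deactivated and shielded), and the (S,S)-ligand, by the side-on approach model for cis-alkenes conjugated to an unsaturated group such as 2,2-dimethylchromenes, should deliver oxygen to the face that gives C3' its final configuration.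

Step 4
Reactants: 8 ethyl (1S,6R)-2,4,4-trimethyl-7-oxabicyclo[4.1.0]hept-2-ene-3-carboxylate; 9 N'-(propan-2-ylidene)-2-nitrobenzenesulfonohydrazide
Product: 13 ethyl (1R,4R)-4-hydroxy-2,6,6-trimethylcyclohex-2-ene-1-carboxylate, via allyl hydrazone 10 (not isolated), via sulfonyl hydrazine 11 (not isolated), via allylic diazene 12 (not isolated)
Conditions: Pd(PPh3)4 (5 mol %), THF, 23 °C; then CF3CH2OH/H2O (1:1), 23 °C
Reagents that add atoms: none
Why: Proposed new method: zerovalent palladium should ionise the allylic C4'–O bond of the γ,δ-epoxy enoate with inversion to a π-allyl alkoxide, the alkoxide deprotonates the sulfonyl hydrazone N–H, and nitrogen attacks C4' (the terminus remote from the ester, C6' being fully substituted) anti to palladium, so that nitrogen replaces oxygen with net retention, cis to the C3' hydroxyl; hydrolysis of the hydrazone, loss of 2-nitrobenzenesulfinic acid and retro-ene loss of N2 from diazene 12 then deliver hydrogen suprafacially to C6' on the face of the C3' oxygen while the double bond moves to C4'=C5', which sets C6' as R from the C4' centre; the closest known reaction types are the palladium-catalysed γ-substitution of γ,δ-epoxy-α,β-unsaturated esters with retention and the Tsuji–Trost allylation of this hydrazide with allylic carbonates followed by allylic diazene rearrangement.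

Step 5
Reactants: 13 ethyl (1R,4R)-4-hydroxy-2,6,6-trimethylcyclohex-2-ene-1-carboxylate
Product: 14 ethyl (1R,4R)-4-[(tert-butyldimethylsilyl)oxy]-2,6,6-trimethylcyclohex-2-ene-1-carboxylate
Conditions: TBSCl, imidazole, DMF, 23 °C
Reagents that add atoms: tert-butyldimethylsilyl chloride, CC(C)(C)[Si](C)(C)Cl
Why: Standard silylation of the secondary allylic alcohol under conditions too mild to touch the base-labile C6' centre.

Step 6
Reactants: 14 ethyl (1R,4R)-4-[(tert-butyldimethylsilyl)oxy]-2,6,6-trimethylcyclohex-2-ene-1-carboxylate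
Product: 15 (1R,4R)-4-[(tert-butyldimethylsilyl)oxy]-2,6,6-trimethylcyclohex-2-ene-1-carbaldehyde
Conditions: i-Bu2AlH (1.1 equiv), CH2Cl2, −78 °C; potassium sodium tartrate workup
Reagents that add atoms: none
Why: Partial hydride reduction of the hindered ester stops at the aluminium hemiacetal at −78 °C, and the neutral workup leaves the C6' centre next to the new aldehyde unchanged.

Step 7
Reactants: 15 (1R,4R)-4-[(tert-butyldimethylsilyl)oxy]-2,6,6-trimethylcyclohex-2-ene-1-carbaldehyde; 16 ethyl (E)-4-(diethoxyphosphoryl)-3-methylbut-2-enoate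
Product: 18 ethyl (2E,4E)-5-[(1R,4R)-4-[(tert-butyldimethylsilyl)oxy]-2,6,6-trimethylcyclohex-2-en-1-yl]-3-methylpenta-2,4-dienoate, via lithium phosphonate 17 (not isolated)
Conditions: 16, LiN(SiMe3)2, THF, −78 °C; then 15, −78 → 0 °C
Reagents that add atoms: none
Why: Horner–Wadsworth–Emmons olefination with the preformed, weakly basic vinylogous phosphonate anion should form C7'=C8' E-selectively and add to the aldehyde faster than it can deprotonate the shielded C6'–H.

Step 8
Reactants: 18 ethyl (2E,4E)-5-[(1R,4R)-4-[(tert-butyldimethylsilyl)oxy]-2,6,6-trimethylcyclohex-2-en-1-yl]-3-methylpenta-2,4-dienoate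
Product: 19 (2E,4E)-5-[(1R,4R)-4-[(tert-butyldimethylsilyl)oxy]-2,6,6-trimethylcyclohex-2-en-1-yl]-3-methylpenta-2,4-dien-1-ol
Conditions: i-Bu2AlH (2.2 equiv), CH2Cl2, −78 °C
Reagents that add atoms: none
Why: 1,2-Reduction of the dienoate to the primary allylic alcohol by the aluminium hydride; no stereocentre is affected.

Step 9
Reactants: 19 (2E,4E)-5-[(1R,4R)-4-[(tert-butyldimethylsilyl)oxy]-2,6,6-trimethylcyclohex-2-en-1-yl]-3-methylpenta-2,4-dien-1-ol
Product: 20 [(2E,4E)-5-[(1R,4R)-4-[(tert-butyldimethylsilyl)oxy]-2,6,6-trimethylcyclohex-2-en-1-yl]-3-methylpenta-2,4-dien-1-yl]triphenylphosphonium bromide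
Conditions: PPh3·HBr, CH2Cl2, 0 → 23 °C
Reagents that add atoms: triphenylphosphine hydrobromide, [Br-].c1ccc(cc1)[PH+](c1ccccc1)c1ccccc1
Why: Wittig salt formation by substitution of the dienylic alcohol through its delocalised cation at the terminal carbon, run without alcohol solvent so that the silyl ether should survive.

Step 10
Reactants: 20 the C15 phosphonium bromide; 21 (2E,4E,6E)-2,7-dimethylocta-2,4,6-trienedial
Product: 23 (2E,4E,6E,8E,10E,12E)-13-[(1R,4R)-4-[(tert-butyldimethylsilyl)oxy]-2,6,6-trimethylcyclohex-2-en-1-yl]-2,7,11-trimethyltrideca-2,4,6,8,10,12-hexaenal, via C15 ylide 22 (not isolated)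
Conditions: NaOMe, MeOH/CH2Cl2, 21 (2.5 equiv), 0 → 23 °C; then cat. I2, CH2Cl2, 23 °C
Reagents that add atoms: none
Why: Wittig olefination forms C11'=C12', the excess dialdehyde keeps it to one end, and iodine equilibrates the sterically hindered Z isomers at C11' (and any at C9') to the all-E aldehyde.

Step 11
Reactants: 23 the C25 hexaenal
Product: 24 (2E,4E,6E,8E,10E,12E)-13-[(1R,4R)-4-[(tert-butyldimethylsilyl)oxy]-2,6,6-trimethylcyclohex-2-en-1-yl]-2,7,11-trimethyltrideca-2,4,6,8,10,12-hexaen-1-ol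
Conditions: NaBH4, MeOH/THF, 0 °C
Reagents that add atoms: none
Why: Borohydride 1,2-reduction of the polyenal to the primary alcohol.

Step 12
Reactants: 24 the C25 hexaenol
Product: 25 [(2E,4E,6E,8E,10E,12E)-13-[(1R,4R)-4-[(tert-butyldimethylsilyl)oxy]-2,6,6-trimethylcyclohex-2-en-1-yl]-2,7,11-trimethyltrideca-2,4,6,8,10,12-hexaen-1-yl]triphenylphosphonium bromide
Conditions: PPh3·HBr, CH2Cl2, 0 °C
Reagents that add atoms: triphenylphosphine hydrobromide, [Br-].c1ccc(cc1)[PH+](c1ccccc1)c1ccccc1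
Why: Wittig salt formation as in step 9, the polyenyl cation being captured at its terminal carbon to keep full conjugation.

Step 13
Reactants: 26 (4R,6R)-4-hydroxy-2,2,6-trimethylcyclohexan-1-one (actinol)
Product: 27 (4R,6R)-4-[(tert-butyldimethylsilyl)oxy]-2,2,6-trimethylcyclohexan-1-one
Conditions: TBSCl, imidazole, DMF, 23 °C
Reagents that add atoms: tert-butyldimethylsilyl chloride, CC(C)(C)[Si](C)(C)Cl
Why: Standard silylation of the secondary alcohol, whose chiral-pool stereocentre becomes C3 of the target.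

Step 14
Reactants: 27 (4R,6R)-4-[(tert-butyldimethylsilyl)oxy]-2,2,6-trimethylcyclohexan-1-one
Product: 29 (4R)-4-[(tert-butyldimethylsilyl)oxy]-2,6,6-trimethylcyclohex-1-en-1-yl trifluoromethanesulfonate, via potassium enolate 28 (not isolated)
Conditions: KN(SiMe3)2, THF, −78 °C; then PhNTf2, −78 → 0 °C
Reagents that add atoms: N-phenylbis(trifluoromethanesulfonimide), O=S(=O)(N(c1ccccc1)S(=O)(=O)C(F)(F)F)C(F)(F)F
Why: Enol triflate formation can only go toward the methyl-bearing carbon because the other α-carbon is quaternary, which fixes the C5=C6 double bond and deliberately removes the methyl stereocentre.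

Step 15
Reactants: 29 the enol triflate; 30 allyltributylstannane
Product: 31 tert-butyldimethyl{[(1R)-3,5,5-trimethyl-4-(prop-2-en-1-yl)cyclohex-3-en-1-yl]oxy}silane
Conditions: Pd(PPh3)4 (5 mol %), LiCl, THF, 65 °C
Reagents that add atoms: none
Why: Stille coupling of the hindered vinyl triflate with the readily transferred allyl group forms the C6–C7 bond with the ring double bond in place.

Step 16
Reactants: 31 the allyl cyclohexene
Product: 32 2-[(4R)-4-[(tert-butyldimethylsilyl)oxy]-2,6,6-trimethylcyclohex-1-en-1-yl]acetaldehyde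
Conditions: OsO4 (2 mol %), NaIO4, 2,6-lutidine, dioxane/H2O, 23 °C
Reagents that add atoms: osmium tetroxide, O=[Os](=O)(=O)=O; sodium periodate, [Na+].[O-]I(=O)(=O)=O
Why: Lemieux–Johnson cleavage, in which the osmium reagent selects the monosubstituted terminal alkene over the shielded tetrasubstituted ring alkene, gives the C7–C8 aldehyde.

Step 17
Reactants: 32 the β-ring acetaldehyde; 33 4-bromofuran-2(5H)-one
Product: 34 4-{2-[(4R)-4-[(tert-butyldimethylsilyl)oxy]-2,6,6-trimethylcyclohex-1-en-1-yl]-1-hydroxyethyl}furan-2(5H)-one (C8 epimers)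
Conditions: CrCl2 (4 equiv), NiCl2 (2 mol %), DMF, 23 °C
Reagents that add atoms: none
Why: Nozaki–Hiyama–Kishi coupling (nickel insertion into the vinylogous acyl bromide, transmetalation to chromium, addition to the aldehyde) forms C8–C9 under neutral conditions that leave the β,γ double bond in place; the new C8 carbinol is formed without control and is later oxidised.

Step 18
Reactants: 34 the butenolide carbinol
Product: 35 4-{2-[(4R)-4-[(tert-butyldimethylsilyl)oxy]-2,6,6-trimethylcyclohex-1-en-1-yl]-1-hydroxyethyl}-2,5-dihydrofuran-2-ol (lactol; C8 epimers and anomers)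
Conditions: i-Bu2AlH (2.5 equiv), CH2Cl2, −78 °C; potassium sodium tartrate workup; used crude
Reagents that add atoms: none
Why: Lactone-to-lactol reduction, the aluminium hemiacetal being stable at −78 °C after the free hydroxyl has consumed one equivalent of hydride.

Step 19
Reactants: 25 the C25 phosphonium bromide; 35 the lactol
Product: 37 (3R,3'R,6'R)-3,3'-bis[(tert-butyldimethylsilyl)oxy]-7,8-dihydro-β,ε-carotene-8,19-diol (all-E; C8 epimers), via C25 ylide 36 (not isolated)
Conditions: NaOMe (3 equiv), MeOH/CH2Cl2, 0 → 23 °C; then cat. I2, CH2Cl2, 23 °C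
Reagents that add atoms: none
Why: Wittig olefination of the lactol through its open (Z)-4-hydroxy-enal form makes C11=C12, the former ring fixes C19 cis to C11 (9E) and releases only the C19 hydroxyl, and iodine equilibrates the hindered 11Z isomer to E.

Step 20
Reactants: 37 the 8,19-diol; 38 dodecanoyl chloride
Product: 39 (3R,3'R,6'R)-3,3'-bis[(tert-butyldimethylsilyl)oxy]-8-hydroxy-7,8-dihydro-β,ε-caroten-19-yl dodecanoate (C8 epimers)
Conditions: 38 (1.05 equiv), 2,4,6-collidine, CH2Cl2, −40 °C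
Reagents that add atoms: none
Why: Chemoselective acylation of the primary allylic C19 hydroxyl over the hindered secondary C8 hydroxyl by the acid chloride at low temperature.

Step 21
Reactants: 39 the 8-hydroxy 19-dodecanoate
Product: 40 (3R,3'R,6'R)-3,3'-bis[(tert-butyldimethylsilyl)oxy]-8-oxo-7,8-dihydro-β,ε-caroten-19-yl dodecanoate
Conditions: MnO2 (activated, excess), CH2Cl2, 23 °C
Reagents that add atoms: none
Why: MnO2 oxidation of the only free alcohol, which is allylic to the polyene, gives the cross-conjugated C8 ketone and merges the C8 epimers, the allylic C3' oxygen being protected as its silyl ether.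

Step 22
Reactants: 40 the bis-silyl ether
Product: 41 (3R,3'R,6'R)-3,3'-dihydroxy-8-oxo-7,8-dihydro-β,ε-caroten-19-yl dodecanoate (siphonaxanthin 19-dodecanoate, CNP0415583.1)
Conditions: HF·pyridine, pyridine/THF, 0 → 23 °C
Reagents that add atoms: none
Why: Buffered fluoride desilylation frees both secondary alcohols without touching the laurate, the polyenone or the acid-sensitive allylic C3' centre.

**Compound list**

1 | ethyl (E)-4-bromo-3-methylbut-2-enoate | CCOC(=O)/C=C(\C)CBr | starting material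
2 | triphenylphosphine | c1ccc(cc1)P(c1ccccc1)c1ccccc1 | starting material
3 | [(E)-3-(ethoxycarbonyl)-2-methylprop-2-en-1-yl]triphenylphosphonium bromide | CCOC(=O)/C=C(\C)C[P+](c1ccccc1)(c1ccccc1)c1ccccc1.[Br-] | intermediate
4 | 3-methylbut-2-enal | CC(C)=CC=O | starting material
5 | ethyl (E)-3-methyl-4-(triphenylphosphoranylidene)but-2-enoate | CCOC(=O)/C=C(\C)C=P(c1ccccc1)(c1ccccc1)c1ccccc1 | intermediate
6 | ethyl (E)-3-methyl-2-(2-methyl-4-oxobutan-2-yl)-4-(triphenylphosphoranylidene)but-2-enoate | CCOC(=O)/C(C(C)(C)CC=O)=C(\C)C=P(c1ccccc1)(c1ccccc1)c1ccccc1 | intermediate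
7 | ethyl 2,6,6-trimethylcyclohexa-1,3-diene-1-carboxylate | CCOC(=O)C1=C(C)C=CCC1(C)C | intermediate
8 | ethyl (1S,6R)-2,4,4-trimethyl-7-oxabicyclo[4.1.0]hept-2-ene-3-carboxylate | CCOC(=O)C1=C(C)[C@@H]2O[C@@H]2CC1(C)C | intermediate
9 | N'-(propan-2-ylidene)-2-nitrobenzenesulfonohydrazide | CC(C)=NNS(=O)(=O)c1ccccc1[N+](=O)[O-] | starting material
10 | ethyl (3S,4R)-4-hydroxy-2,6,6-trimethyl-3-[1-(2-nitrophenylsulfonyl)-2-(propan-2-ylidene)hydrazinyl]cyclohex-1-ene-1-carboxylate | CCOC(=O)C1=C(C)[C@H](N(N=C(C)C)S(=O)(=O)c2ccccc2[N+](=O)[O-])[C@H](O)CC1(C)C | intermediate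
11 | ethyl (3S,4R)-4-hydroxy-2,6,6-trimethyl-3-[1-(2-nitrophenylsulfonyl)hydrazinyl]cyclohex-1-ene-1-carboxylate | CCOC(=O)C1=C(C)[C@H](N(N)S(=O)(=O)c2ccccc2[N+](=O)[O-])[C@H](O)CC1(C)C | intermediate
12 | ethyl (3S,4R)-3-diazenyl-4-hydroxy-2,6,6-trimethylcyclohex-1-ene-1-carboxylate | CCOC(=O)C1=C(C)[C@H](N=N)[C@H](O)CC1(C)C | intermediate
13 | ethyl (1R,4R)-4-hydroxy-2,6,6-trimethylcyclohex-2-ene-1-carboxylate | CCOC(=O)[C@H]1C(C)=C[C@H](O)CC1(C)C | intermediate
14 | ethyl (1R,4R)-4-[(tert-butyldimethylsilyl)oxy]-2,6,6-trimethylcyclohex-2-ene-1-carboxylate | CCOC(=O)[C@H]1C(C)=C[C@H](O[Si](C)(C)C(C)(C)C)CC1(C)C | intermediate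
15 | (1R,4R)-4-[(tert-butyldimethylsilyl)oxy]-2,6,6-trimethylcyclohex-2-ene-1-carbaldehyde | O=C[C@H]1C(C)=C[C@H](O[Si](C)(C)C(C)(C)C)CC1(C)C | intermediate
16 | ethyl (E)-4-(diethoxyphosphoryl)-3-methylbut-2-enoate | CCOC(=O)/C=C(\C)CP(=O)(OCC)OCC | starting material
17 | lithium salt of the C4 carbanion of 16 | CCOC(=O)/C=C(\C)[CH-]P(=O)(OCC)OCC.[Li+] | intermediate
18 | ethyl (2E,4E)-5-[(1R,4R)-4-[(tert-butyldimethylsilyl)oxy]-2,6,6-trimethylcyclohex-2-en-1-yl]-3-methylpenta-2,4-dienoate | CCOC(=O)/C=C(C)/C=C/[C@H]1C(C)=C[C@H](O[Si](C)(C)C(C)(C)C)CC1(C)C | intermediate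
19 | (2E,4E)-5-[(1R,4R)-4-[(tert-butyldimethylsilyl)oxy]-2,6,6-trimethylcyclohex-2-en-1-yl]-3-methylpenta-2,4-dien-1-ol | OC/C=C(C)/C=C/[C@H]1C(C)=C[C@H](O[Si](C)(C)C(C)(C)C)CC1(C)C | intermediate
20 | [(2E,4E)-5-[(1R,4R)-4-[(tert-butyldimethylsilyl)oxy]-2,6,6-trimethylcyclohex-2-en-1-yl]-3-methylpenta-2,4-dien-1-yl]triphenylphosphonium bromide | c1ccc(cc1)[P+](c1ccccc1)(c1ccccc1)C/C=C(C)/C=C/[C@H]1C(C)=C[C@H](O[Si](C)(C)C(C)(C)C)CC1(C)C.[Br-] | intermediate
21 | (2E,4E,6E)-2,7-dimethylocta-2,4,6-trienedial | O=C/C(C)=C/C=C/C=C(C)/C=O | starting material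
22 | ylide of 20 (C15 phosphorane) | c1ccc(cc1)P(c1ccccc1)(c1ccccc1)=C/C=C(C)/C=C/[C@H]1C(C)=C[C@H](O[Si](C)(C)C(C)(C)C)CC1(C)C | intermediate
23 | (2E,4E,6E,8E,10E,12E)-13-[(1R,4R)-4-[(tert-butyldimethylsilyl)oxy]-2,6,6-trimethylcyclohex-2-en-1-yl]-2,7,11-trimethyltrideca-2,4,6,8,10,12-hexaenal | O=C/C(C)=C/C=C/C=C(C)/C=C/C=C(C)/C=C/[C@H]1C(C)=C[C@H](O[Si](C)(C)C(C)(C)C)CC1(C)C | intermediate
24 | (2E,4E,6E,8E,10E,12E)-13-[(1R,4R)-4-[(tert-butyldimethylsilyl)oxy]-2,6,6-trimethylcyclohex-2-en-1-yl]-2,7,11-trimethyltrideca-2,4,6,8,10,12-hexaen-1-ol | OC/C(C)=C/C=C/C=C(C)/C=C/C=C(C)/C=C/[C@H]1C(C)=C[C@H](O[Si](C)(C)C(C)(C)C)CC1(C)C | intermediate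
25 | [(2E,4E,6E,8E,10E,12E)-13-[(1R,4R)-4-[(tert-butyldimethylsilyl)oxy]-2,6,6-trimethylcyclohex-2-en-1-yl]-2,7,11-trimethyltrideca-2,4,6,8,10,12-hexaen-1-yl]triphenylphosphonium bromide | c1ccc(cc1)[P+](c1ccccc1)(c1ccccc1)C/C(C)=C/C=C/C=C(C)/C=C/C=C(C)/C=C/[C@H]1C(C)=C[C@H](O[Si](C)(C)C(C)(C)C)CC1(C)C.[Br-] | intermediate
26 | (4R,6R)-4-hydroxy-2,2,6-trimethylcyclohexan-1-one | CC1(C)C[C@H](O)C[C@@H](C)C1=O | starting material
27 | (4R,6R)-4-[(tert-butyldimethylsilyl)oxy]-2,2,6-trimethylcyclohexan-1-one | CC1(C)C[C@H](O[Si](C)(C)C(C)(C)C)C[C@@H](C)C1=O | intermediate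
28 | potassium (4R)-4-[(tert-butyldimethylsilyl)oxy]-2,6,6-trimethylcyclohex-1-en-1-olate | [K+].[O-]C1=C(C)C[C@@H](O[Si](C)(C)C(C)(C)C)CC1(C)C | intermediate
29 | (4R)-4-[(tert-butyldimethylsilyl)oxy]-2,6,6-trimethylcyclohex-1-en-1-yl trifluoromethanesulfonate | FC(F)(F)S(=O)(=O)OC1=C(C)C[C@@H](O[Si](C)(C)C(C)(C)C)CC1(C)C | intermediate
30 | allyltributylstannane | C=CC[Sn](CCCC)(CCCC)CCCC | starting material
31 | tert-butyldimethyl{[(1R)-3,5,5-trimethyl-4-(prop-2-en-1-yl)cyclohex-3-en-1-yl]oxy}silane | C=CCC1=C(C)C[C@@H](O[Si](C)(C)C(C)(C)C)CC1(C)C | intermediate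
32 | 2-[(4R)-4-[(tert-butyldimethylsilyl)oxy]-2,6,6-trimethylcyclohex-1-en-1-yl]acetaldehyde | O=CCC1=C(C)C[C@@H](O[Si](C)(C)C(C)(C)C)CC1(C)C | intermediate
33 | 4-bromofuran-2(5H)-one | O=C1C=C(Br)CO1 | starting material
34 | 4-{2-[(4R)-4-[(tert-butyldimethylsilyl)oxy]-2,6,6-trimethylcyclohex-1-en-1-yl]-1-hydroxyethyl}furan-2(5H)-one (C8 epimers) | O=C1C=C(CO1)C(O)CC1=C(C)C[C@@H](O[Si](C)(C)C(C)(C)C)CC1(C)C | intermediate
35 | 4-{2-[(4R)-4-[(tert-butyldimethylsilyl)oxy]-2,6,6-trimethylcyclohex-1-en-1-yl]-1-hydroxyethyl}-2,5-dihydrofuran-2-ol (C8 epimers, anomers) | OC1OCC(=C1)C(O)CC1=C(C)C[C@@H](O[Si](C)(C)C(C)(C)C)CC1(C)C | intermediate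
36 | ylide of 25 (C25 phosphorane) | c1ccc(cc1)P(c1ccccc1)(c1ccccc1)=C/C(C)=C/C=C/C=C(C)/C=C/C=C(C)/C=C/[C@H]1C(C)=C[C@H](O[Si](C)(C)C(C)(C)C)CC1(C)C | intermediate
37 | (3R,3'R,6'R)-3,3'-bis[(tert-butyldimethylsilyl)oxy]-7,8-dihydro-β,ε-carotene-8,19-diol (C8 epimers) | OC\C(=C/C=C/C(C)=C/C=C/C=C(C)/C=C/C=C(C)/C=C/[C@H]1C(C)=C[C@H](O[Si](C)(C)C(C)(C)C)CC1(C)C)C(O)CC1=C(C)C[C@@H](O[Si](C)(C)C(C)(C)C)CC1(C)C | intermediate
38 | dodecanoyl chloride | CCCCCCCCCCCC(=O)Cl | starting material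
39 | (3R,3'R,6'R)-3,3'-bis[(tert-butyldimethylsilyl)oxy]-8-hydroxy-7,8-dihydro-β,ε-caroten-19-yl dodecanoate (C8 epimers) | CCCCCCCCCCCC(=O)OC\C(=C/C=C/C(C)=C/C=C/C=C(C)/C=C/C=C(C)/C=C/[C@H]1C(C)=C[C@H](O[Si](C)(C)C(C)(C)C)CC1(C)C)C(O)CC1=C(C)C[C@@H](O[Si](C)(C)C(C)(C)C)CC1(C)C | intermediate
40 | (3R,3'R,6'R)-3,3'-bis[(tert-butyldimethylsilyl)oxy]-8-oxo-7,8-dihydro-β,ε-caroten-19-yl dodecanoate | CCCCCCCCCCCC(=O)OC\C(=C/C=C/C(C)=C/C=C/C=C(C)/C=C/C=C(C)/C=C/[C@H]1C(C)=C[C@H](O[Si](C)(C)C(C)(C)C)CC1(C)C)C(=O)CC1=C(C)C[C@@H](O[Si](C)(C)C(C)(C)C)CC1(C)C | intermediate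
41 | (3R,3'R,6'R)-3,3'-dihydroxy-8-oxo-7,8-dihydro-β,ε-caroten-19-yl dodecanoate | CCCCCCCCCCCC(=O)OC\C(=C/C=C/C(C)=C/C=C/C=C(C)/C=C/C=C(C)/C=C/[C@H]1C(C)=C[C@H](O)CC1(C)C)C(=O)CC1=C(C)C[C@@H](O)CC1(C)C | target

**Step count and risks**

Total step count: 22. Longest linear sequence: 16 steps (steps 1 to 12, then 19 to 22); the β-end branch (steps 13 to 18) joins at step 19.

Steps most likely to fail:

Step 4 (proposed new method). The π-allyl palladium alkoxide may undergo β-hydride elimination to a hydroxy diene or ketone, or ionisation beside the tetrasubstituted electron-poor alkene may be too slow for amination to compete. The fallback sets out from 8 and comes back at 14. Acid-catalysed hydrolysis (HClO4 cat., THF/H2O, 0 °C) opens the epoxide at the allylic carbon C4' with inversion to ethyl (3R,4R)-3,4-dihydroxy-2,6,6-trimethylcyclohex-1-ene-1-carboxylate F1. TBSCl and imidazole at −20 °C silylate the less hindered C3' hydroxyl to ethyl (3R,4R)-4-[(tert-butyldimethylsilyl)oxy]-3-hydroxy-2,6,6-trimethylcyclohex-1-ene-1-carboxylate F2. Mitsunobu displacement with 2-nitrobenzenesulfonyl hydrazide (PPh3, diethyl azodicarboxylate, N-methylmorpholine, THF, −30 °C) inverts C4' to ethyl (3S,4R)-4-[(tert-butyldimethylsilyl)oxy]-2,6,6-trimethyl-3-[1-(2-nitrophenylsulfonyl)hydrazinyl]cyclohex-1-ene-1-carboxylate F3. On warming to 23 °C this loses the sulfinic acid to ethyl (3S,4R)-4-[(tert-butyldimethylsilyl)oxy]-3-diazenyl-2,6,6-trimethylcyclohex-1-ene-1-carboxylate F4, which loses N2 by retro-ene reaction to give 14.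

Step 3. Enantioface discrimination may be insufficient for a cis-alkene whose conjugating partner is an ester-bearing alkene and not an arene, so that material of low enantiomeric purity is passed on. The fallback sets out from 13 (as delivered by steps 3 and 4) and comes back at 13. Esterification with (1S)-camphanic chloride (Et3N, DMAP, CH2Cl2) gives ethyl (1R,4R)-2,6,6-trimethyl-4-{[(1S,4R)-4,7,7-trimethyl-3-oxo-2-oxabicyclo[2.2.1]heptane-1-carbonyl]oxy}cyclohex-2-ene-1-carboxylate F5 together with the camphanate of the enantiomeric alcohol, ethyl (1S,4S)-2,6,6-trimethyl-4-{[(1S,4R)-4,7,7-trimethyl-3-oxo-2-oxabicyclo[2.2.1]heptane-1-carbonyl]oxy}cyclohex-2-ene-1-carboxylate F6. The diastereomers are separated by crystallisation or chromatography, and neutral transesterification of F5 (Ti(OEt)4, EtOH, 70 °C) returns enantiopure 13.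

Step 19. The lactol may dehydrate to the furan, and olefination of the free hydroxy enal with the valuable ylide may stall. The fallback sets out from 34 and comes back at 37. Ring opening of the butenolide with MeNH(OMe)·HCl and AlMe3 (CH2Cl2, 0 °C) gives (E)-3-{2-[(4R)-4-[(tert-butyldimethylsilyl)oxy]-2,6,6-trimethylcyclohex-1-en-1-yl]-1-hydroxyethyl}-4-hydroxy-N-methoxy-N-methylbut-2-enamide F7. Immediate silylation (Et3SiCl, imidazole) gives its bis(triethylsilyl) ether F8. i-Bu2AlH (THF, −78 °C) gives the open-chain (E)-3-{2-[(4R)-4-[(tert-butyldimethylsilyl)oxy]-2,6,6-trimethylcyclohex-1-en-1-yl]-1-[(triethylsilyl)oxy]ethyl}-4-[(triethylsilyl)oxy]but-2-enal F9, which can neither close to a lactol nor dehydrate. Wittig olefination with ylide 36 (from 25, NaN(SiMe3)2, THF, −78 → 0 °C) gives (3R,3'R,6'R)-3,3'-bis[(tert-butyldimethylsilyl)oxy]-8,19-bis[(triethylsilyl)oxy]-7,8-dihydro-β,ε-carotene F10. Pyridinium p-toluenesulfonate in MeOH/CH2Cl2 at 0 °C removes both triethylsilyl groups, leaves the tert-butyldimethylsilyl ethers and gives 37.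

Further compounds
F1 | step 4 | ethyl (3R,4R)-3,4-dihydroxy-2,6,6-trimethylcyclohex-1-ene-1-carboxylate | CCOC(=O)C1=C(C)[C@@H](O)[C@H](O)CC1(C)C
F2 | step 4 | ethyl (3R,4R)-4-[(tert-butyldimethylsilyl)oxy]-3-hydroxy-2,6,6-trimethylcyclohex-1-ene-1-carboxylate | CCOC(=O)C1=C(C)[C@@H](O)[C@H](O[Si](C)(C)C(C)(C)C)CC1(C)C
F3 | step 4 | ethyl (3S,4R)-4-[(tert-butyldimethylsilyl)oxy]-2,6,6-trimethyl-3-[1-(2-nitrophenylsulfonyl)hydrazinyl]cyclohex-1-ene-1-carboxylate | CCOC(=O)C1=C(C)[C@H](N(N)S(=O)(=O)c2ccccc2[N+](=O)[O-])[C@H](O[Si](C)(C)C(C)(C)C)CC1(C)C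
F4 | step 4 | ethyl (3S,4R)-4-[(tert-butyldimethylsilyl)oxy]-3-diazenyl-2,6,6-trimethylcyclohex-1-ene-1-carboxylate | CCOC(=O)C1=C(C)[C@H](N=N)[C@H](O[Si](C)(C)C(C)(C)C)CC1(C)C
F5 | step 3 | ethyl (1R,4R)-2,6,6-trimethyl-4-{[(1S,4R)-4,7,7-trimethyl-3-oxo-2-oxabicyclo[2.2.1]heptane-1-carbonyl]oxy}cyclohex-2-ene-1-carboxylate | CCOC(=O)[C@H]1C(C)=C[C@H](OC(=O)[C@@]23CC[C@@](C)(C(=O)O2)C3(C)C)CC1(C)C
F6 | step 3 | ethyl (1S,4S)-2,6,6-trimethyl-4-{[(1S,4R)-4,7,7-trimethyl-3-oxo-2-oxabicyclo[2.2.1]heptane-1-carbonyl]oxy}cyclohex-2-ene-1-carboxylate | CCOC(=O)[C@@H]1C(C)=C[C@@H](OC(=O)[C@@]23CC[C@@](C)(C(=O)O2)C3(C)C)CC1(C)C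
F7 | step 19 | (E)-3-{2-[(4R)-4-[(tert-butyldimethylsilyl)oxy]-2,6,6-trimethylcyclohex-1-en-1-yl]-1-hydroxyethyl}-4-hydroxy-N-methoxy-N-methylbut-2-enamide (C8 epimers) | CON(C)C(=O)/C=C(\CO)C(O)CC1=C(C)C[C@@H](O[Si](C)(C)C(C)(C)C)CC1(C)C
F8 | step 19 | (E)-3-{2-[(4R)-4-[(tert-butyldimethylsilyl)oxy]-2,6,6-trimethylcyclohex-1-en-1-yl]-1-[(triethylsilyl)oxy]ethyl}-N-methoxy-N-methyl-4-[(triethylsilyl)oxy]but-2-enamide (C8 epimers) | CON(C)C(=O)/C=C(\CO[Si](CC)(CC)CC)C(O[Si](CC)(CC)CC)CC1=C(C)C[C@@H](O[Si](C)(C)C(C)(C)C)CC1(C)C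
F9 | step 19 | (E)-3-{2-[(4R)-4-[(tert-butyldimethylsilyl)oxy]-2,6,6-trimethylcyclohex-1-en-1-yl]-1-[(triethylsilyl)oxy]ethyl}-4-[(triethylsilyl)oxy]but-2-enal (C8 epimers) | O=C/C=C(\CO[Si](CC)(CC)CC)C(O[Si](CC)(CC)CC)CC1=C(C)C[C@@H](O[Si](C)(C)C(C)(C)C)CC1(C)C
F10 | step 19 | (3R,3'R,6'R)-3,3'-bis[(tert-butyldimethylsilyl)oxy]-8,19-bis[(triethylsilyl)oxy]-7,8-dihydro-β,ε-carotene (C8 epimers) | CC[Si](CC)(CC)OC\C(=C/C=C/C(C)=C/C=C/C=C(C)/C=C/C=C(C)/C=C/[C@H]1C(C)=C[C@H](O[Si](C)(C)C(C)(C)C)CC1(C)C)C(O[Si](CC)(CC)CC)CC1=C(C)C[C@@H](O[Si](C)(C)C(C)(C)C)CC1(C)C
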